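**Strategy.** The ring bond C3–C4 (hemiketal carbon to the methyl-bearing carbon) is made as the closing bond of a temporary cyclobutanone. The 3-hydroxy-1,2-dioxane ring O1–O2–C3–C4–C5–C6 is a cyclobutanol C3–C4–C5–C6 with dioxygen inserted into C3–C6, and the unit C3(=O)–C4H(CH3) is what a Markovnikov alkene hydroacylation produces. Cobalt-catalysed 4-exo hydroacylation of the acyclic aldehyde 2-allyl-2,4-dimethyl-12-phenyldodecanal therefore joins the aldehyde carbon (C3) to the internal alkene carbon (C4), creates the C4 methyl group and stereocentre, and closes the cyclobutanone. Reformatsky addition and aerobic cobalt-mediated ring expansion at the quaternary carbon then open the four-membered ring into the peroxy-hemiketal.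

Key step: step 4

Assumption: atoms are labelled as in the 1,2-dioxane (O1, O2, C3–C6; C7 and C8 are the first side-chain carbons), and the chiral ligands of steps 1 and 4 are used as whichever antipode gives the configuration drawn.

Step 1
Reactants: 1 (8-bromooctyl)benzene; 2 (3E)-pent-3-en-2-one
Product: 4 (4R)-4-methyl-12-phenyldodecan-2-one, via Grignard reagent 3 (not isolated)
Conditions: 1, Mg, Et2O; then 2, CuBr·SMe2 (5 mol %), (S)-1-[(RP)-2-(diphenylphosphino)ferrocenyl]ethyldicyclohexylphosphine (6 mol %), t-BuOMe, −75 °C; 1 M HCl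
Reagents that add atoms: none
Why: Copper-catalysed asymmetric conjugate addition of a Grignard reagent to an acyclic (E)-enone should set C8 as R, the chiral ferrocenyl diphosphine–copper complex selecting the enone face (catalyst control).

Step 2
Reactants: 4 (4R)-4-methyl-12-phenyldodecan-2-one; 5 (methoxymethyl)triphenylphosphonium chloride
Product: 8 (4R)-2,4-dimethyl-12-phenyldodecanal (both C2 epimers), via phosphorus ylide 6 (not isolated), via methyl enol ether 7 (not isolated)
Conditions: 5, KOtBu, THF, 0 °C to rt; then 2 M HCl, THF, rt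
Reagents that add atoms: water, O
Why: Wittig methoxymethylenation of the methyl ketone and hydrolysis of the enol ether should give the one-carbon-homologated alpha-methyl aldehyde; the new alpha-stereocentre is left uncontrolled because it is erased in step 6.

Step 3
Reactants: 8 (4R)-2,4-dimethyl-12-phenyldodecanal; 9 prop-2-en-1-ol
Product: 12 (4R)-2,4-dimethyl-12-phenyl-2-(prop-2-en-1-yl)dodecanal (both C2 epimers), via diallyl acetal 10 (not isolated), via allyl enol ether 11 (not isolated)
Conditions: 9 (excess), TsOH (cat.), toluene, reflux (Dean–Stark); then mesitylene, 165 °C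
Reagents that add atoms: none
Why: Acetal formation, thermal loss of allyl alcohol to the allyl enol ether and aliphatic Claisen rearrangement should install the allyl group at the alpha-carbon; the quaternary centre forms as both epimers, which is harmless because this carbon becomes a planar radical in step 6.

Step 4
Reactants: 12 (4R)-2,4-dimethyl-12-phenyl-2-(prop-2-en-1-yl)dodecanal
Product: 13 (4R)-2,4-dimethyl-2-[(2R)-2-methyl-10-phenyldecyl]cyclobutan-1-one (both epimers at the quaternary ring carbon)
Conditions: CoCl2 (5 mol %), (2S,4S)-2,4-bis(diphenylphosphino)pentane (5 mol %), Zn (10 mol %), MeCN, 50 °C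
Reagents that add atoms: none
Why: Zinc reduces CoCl2 to a zerovalent cobalt–bisphosphine species that inserts into the aldehyde C–H bond; the acyl cobalt hydride adds across the pendant alkene with hydride going to the terminal CH2 (which becomes the C4 methyl) and cobalt to the internal carbon, and C–C reductive elimination from the five-membered acyl–alkyl cobaltacycle forms the C3–C4 bond. The closest known reaction type is the cobalt-catalysed enantioselective intramolecular hydroacylation of alpha-quaternary pent-4-enals to 2-methylcyclobutanones, the Markovnikov counterpart of the rhodium-catalysed cyclopentanone synthesis. The cyclobutanone ring C3–C4–C5–C6 is closed in the 4-exo-trig mode. The new stereocentre C4 is set by the chiral bisphosphine in the face-selective hydrometalation (catalyst control, since CH3 and CH2R at the quaternary carbon bias the substrate only weakly), while the quaternary carbon is carried as both epimers because step 6 erases it. The step needs 4-exo over 5-endo insertion and no decarbonylation or alkene migration; the fully substituted alpha-carbon (no enolisation, gem-dialkyl effect) and the small-bite-angle bisphosphine on cobalt should secure this.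

Step 5
Reactants: 13 (4R)-2,4-dimethyl-2-[(2R)-2-methyl-10-phenyldecyl]cyclobutan-1-one; 14 tert-butyl bromoacetate
Product: 16 tert-butyl 2-{(2R)-1-hydroxy-2,4-dimethyl-4-[(2R)-2-methyl-10-phenyldecyl]cyclobutyl}acetate (epimers at C1 and C4 of the ring), via zinc enolate 15 (not isolated)
Conditions: Zn (TMSCl-activated), 14, THF, 40 °C; then 13, 0 °C to rt; cold 0.5 M HCl
Reagents that add atoms: none
Why: Reformatsky addition of the non-basic zinc enolate to the strained cyclobutanone carbonyl should proceed without enolising C4; the carbinol configuration is irrelevant because C3 later becomes a hemiketal under thermodynamic control.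

Step 6
Reactants: 16 tert-butyl 2-{(2R)-1-hydroxy-2,4-dimethyl-4-[(2R)-2-methyl-10-phenyldecyl]cyclobutyl}acetate
Product: 18 tert-butyl 2-{(3S,4R,6S)-3-hydroxy-4,6-dimethyl-6-[(2R)-2-methyl-10-phenyldecyl]-1,2-dioxan-3-yl}acetate (separated from its C6 epimer), via open-chain hydroperoxy ketone 17 (not isolated)
Conditions: Co(acac)2 (20 mol %), O2 (1 atm), MeCN, 40 °C; chromatography
Reagents that add atoms: dioxygen, O=O
Why: Cobalt-mediated aerobic oxidative ring expansion of the cyclobutanol (alkoxy radical, beta-scission toward the quaternary carbon, capture of O2, peroxy-hemiketalisation) inserts dioxygen into C3–C6; C3 should settle as the anomerically favoured axial hydroxyl by ring–chain equilibration and C4 is untouched, but O2 is captured at the planar C6 radical without facial bias, so the 6S product must be separated from its 6R ring diastereomer.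

Step 7
Reactants: 18 tert-butyl 2-{(3S,4R,6S)-3-hydroxy-4,6-dimethyl-6-[(2R)-2-methyl-10-phenyldecyl]-1,2-dioxan-3-yl}acetate
Product: 19 2-{(3S,4R,6S)-3-hydroxy-4,6-dimethyl-6-[(2R)-2-methyl-10-phenyldecyl]-1,2-dioxan-3-yl}acetic acid
Conditions: TFA/CH2Cl2 (1:4), 0 °C
Reagents that add atoms: none
Why: Acidolysis of the tert-butyl ester should leave the cyclic peroxy-hemiketal intact, the ring form protecting the beta-keto acid from decarboxylation, and no stereocentre should be touched at 0 °C.

**Compound list**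

1 | (8-bromooctyl)benzene | BrCCCCCCCCc1ccccc1 | starting material
2 | (3E)-pent-3-en-2-one | C/C=C/C(C)=O | starting material
3 | (8-phenyloctyl)magnesium bromide | Br[Mg]CCCCCCCCc1ccccc1 | intermediate
4 | (4R)-4-methyl-12-phenyldodecan-2-one | C[C@H](CCCCCCCCc1ccccc1)CC(C)=O | intermediate
5 | (methoxymethyl)triphenylphosphonium chloride | COC[P+](c1ccccc1)(c1ccccc1)c1ccccc1.[Cl-] | starting material
6 | (methoxymethylidene)triphenylphosphorane | COC=P(c1ccccc1)(c1ccccc1)c1ccccc1 | intermediate
7 | (4R)-1-methoxy-2,4-dimethyl-12-phenyldodec-1-ene (E/Z) | C[C@H](CCCCCCCCc1ccccc1)CC(C)=COC | intermediate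
8 | (4R)-2,4-dimethyl-12-phenyldodecanal (C2 epimers) | C[C@H](CCCCCCCCc1ccccc1)CC(C)C=O | intermediate
9 | prop-2-en-1-ol | C=CCO | starting material
10 | (4R)-2,4-dimethyl-12-phenyl-1,1-bis(prop-2-en-1-yloxy)dodecane | C[C@H](CCCCCCCCc1ccccc1)CC(C)C(OCC=C)OCC=C | intermediate
11 | (4R)-2,4-dimethyl-12-phenyl-1-(prop-2-en-1-yloxy)dodec-1-ene | C[C@H](CCCCCCCCc1ccccc1)CC(C)=COCC=C | intermediate
12 | (4R)-2,4-dimethyl-12-phenyl-2-(prop-2-en-1-yl)dodecanal (C2 epimers) | C[C@H](CCCCCCCCc1ccccc1)CC(C)(CC=C)C=O | intermediate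
13 | (4R)-2,4-dimethyl-2-[(2R)-2-methyl-10-phenyldecyl]cyclobutan-1-one (C2 epimers) | C[C@H](CCCCCCCCc1ccccc1)CC1(C)C[C@@H](C)C1=O | intermediate
14 | tert-butyl bromoacetate | BrCC(=O)OC(C)(C)C | starting material
15 | (2-tert-butoxy-2-oxoethyl)zinc bromide | Br[Zn]CC(=O)OC(C)(C)C | intermediate
16 | tert-butyl 2-{(2R)-1-hydroxy-2,4-dimethyl-4-[(2R)-2-methyl-10-phenyldecyl]cyclobutyl}acetate | C[C@H](CCCCCCCCc1ccccc1)CC1(C)C[C@@H](C)C1(O)CC(=O)OC(C)(C)C | intermediate
17 | tert-butyl (4R,6S,8R)-6-hydroperoxy-4,6,8-trimethyl-3-oxo-16-phenylhexadecanoate | C[C@H](CCCCCCCCc1ccccc1)C[C@@](OO)(C)C[C@@H](C)C(=O)CC(=O)OC(C)(C)C | intermediate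
18 | tert-butyl 2-{(3S,4R,6S)-3-hydroxy-4,6-dimethyl-6-[(2R)-2-methyl-10-phenyldecyl]-1,2-dioxan-3-yl}acetate | C[C@H](CCCCCCCCc1ccccc1)C[C@@]1(C)C[C@@H](C)[C@](O)(CC(=O)OC(C)(C)C)OO1 | intermediate
19 | 2-{(3S,4R,6S)-3-hydroxy-4,6-dimethyl-6-[(2R)-2-methyl-10-phenyldecyl]-1,2-dioxan-3-yl}acetic acid | C[C@H](CCCCCCCCc1ccccc1)C[C@@]1(C)C[C@@H](C)[C@](O)(CC(=O)O)OO1 | target

**Step count and risks**

Total steps: 7. Longest linear sequence: 7 (from 1).

Most likely to fail, in order:

1. Step 6. Dioxygen is captured at the planar C6 radical with no facial selection, so half of the material is expected as the C6 epimer. The cyclobutyloxy radical may also partition into scission toward C4 or loss of the acetate arm. The fallback sets out from 4 and returns at 18, installing the peroxide stereospecifically before the chain is completed.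
   - Catalytic asymmetric Corey–Chaykovsky epoxidation of 4 (Me3S(O)I, NaH, LaLi3(binaphthoxide)3, an aryl phosphine oxide) should give (2R)-2-methyl-2-[(2R)-2-methyl-10-phenyldecyl]oxirane F1.
   - MoO2(acac)2-catalysed perhydrolysis with ethereal H2O2 should open F1 at the tertiary carbon with inversion to (2S,4R)-2-hydroperoxy-2,4-dimethyl-12-phenyldodecan-1-ol F2.
   - Selective peroxyketalisation of the hydroperoxide (2-methoxypropene, PPTS) should give (2S,4R)-2-[(2-methoxypropan-2-yl)peroxy]-2,4-dimethyl-12-phenyldodecan-1-ol F3.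
   - Dess–Martin oxidation should give (2S,4R)-2-[(2-methoxypropan-2-yl)peroxy]-2,4-dimethyl-12-phenyldodecanal F4.
   - Horner–Wadsworth–Emmons olefination with the dianion of tert-butyl 4-(diethoxyphosphoryl)-3-oxopentanoate (NaH) should give tert-butyl (4E,6S,8R)-6-[(2-methoxypropan-2-yl)peroxy]-4,6,8-trimethyl-3-oxo-16-phenylhexadec-4-enoate F5.
   - Metal-free conjugate reduction (Hantzsch ester, ammonium salt catalyst) should give tert-butyl (6S,8R)-6-[(2-methoxypropan-2-yl)peroxy]-4,6,8-trimethyl-3-oxo-16-phenylhexadecanoate F6.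
   - Aqueous AcOH should remove the peroxyketal, and the freed hydroperoxide should close onto the C3 ketone to give 18. In this fallback C6 is fixed by the inversion, and C4 is obtained as two epimers that are separated.

2. Step 4. Hydride may be delivered with the opposite regiochemistry (5-endo closure to a cyclopentanone), the acyl cobalt hydride may decarbonylate, the alkene may migrate, or the substrate rather than the catalyst may decide the C4 face. The fallback sets out from 4 and returns at 13.
   - Spiroannelation of 4 with the ylide from cyclopropyldiphenylsulfonium tetrafluoroborate (KOH, DMSO) should give 2-methyl-2-[(2R)-2-methyl-10-phenyldecyl]-1-oxaspiro[2.2]pentane F7.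
   - HBF4-promoted ring expansion should give 2-methyl-2-[(2R)-2-methyl-10-phenyldecyl]cyclobutan-1-one F8.
   - Condensation with (S)-1-amino-2-(methoxymethyl)pyrrolidine (SAMP) should give N-[(2S)-2-(methoxymethyl)pyrrolidin-1-yl]-2-methyl-2-[(2R)-2-methyl-10-phenyldecyl]cyclobutan-1-imine F9.
   - Deprotonation at the only enolisable alpha-carbon (LDA) and methylation with MeI should give (4R)-N-[(2S)-2-(methoxymethyl)pyrrolidin-1-yl]-2,4-dimethyl-2-[(2R)-2-methyl-10-phenyldecyl]cyclobutan-1-imine F10, with C4 set by the auxiliary.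
   - Ozonolysis of the hydrazone should return 13.

3. Step 7. Acid may promote heterolysis of the tertiary C6–O bond, ring opening followed by loss of CO2 from the beta-keto acid, or epimerisation at C4. The fallback sets out from 13 and returns at 19.
   - Reformatsky addition with methyl bromoacetate should give methyl 2-{(2R)-1-hydroxy-2,4-dimethyl-4-[(2R)-2-methyl-10-phenyldecyl]cyclobutyl}acetate F11.
   - The same Co(acac)2/O2 ring expansion should give methyl 2-{(3S,4R,6S)-3-hydroxy-4,6-dimethyl-6-[(2R)-2-methyl-10-phenyldecyl]-1,2-dioxan-3-yl}acetate F12.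
   - Pig liver esterase in pH 7 phosphate buffer should hydrolyse the ester under neutral conditions to 19.

**Further compounds**

F1 | step 6 | (2R)-2-methyl-2-[(2R)-2-methyl-10-phenyldecyl]oxirane | C[C@H](CCCCCCCCc1ccccc1)C[C@]1(C)CO1
F2 | step 6 | (2S,4R)-2-hydroperoxy-2,4-dimethyl-12-phenyldodecan-1-ol | C[C@H](CCCCCCCCc1ccccc1)C[C@@](OO)(C)CO
F3 | step 6 | (2S,4R)-2-[(2-methoxypropan-2-yl)peroxy]-2,4-dimethyl-12-phenyldodecan-1-ol | C[C@H](CCCCCCCCc1ccccc1)C[C@@](OOC(C)(C)OC)(C)CO
F4 | step 6 | (2S,4R)-2-[(2-methoxypropan-2-yl)peroxy]-2,4-dimethyl-12-phenyldodecanal | C[C@H](CCCCCCCCc1ccccc1)C[C@@](OOC(C)(C)OC)(C)C=O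
F5 | step 6 | tert-butyl (4E,6S,8R)-6-[(2-methoxypropan-2-yl)peroxy]-4,6,8-trimethyl-3-oxo-16-phenylhexadec-4-enoate | C[C@H](CCCCCCCCc1ccccc1)C[C@@](OOC(C)(C)OC)(C)/C=C(\C)C(=O)CC(=O)OC(C)(C)C
F6 | step 6 | tert-butyl (6S,8R)-6-[(2-methoxypropan-2-yl)peroxy]-4,6,8-trimethyl-3-oxo-16-phenylhexadecanoate | C[C@H](CCCCCCCCc1ccccc1)C[C@@](OOC(C)(C)OC)(C)CC(C)C(=O)CC(=O)OC(C)(C)C
F7 | step 4 | 2-methyl-2-[(2R)-2-methyl-10-phenyldecyl]-1-oxaspiro[2.2]pentane | C[C@H](CCCCCCCCc1ccccc1)CC1(C)OC12CC2
F8 | step 4 | 2-methyl-2-[(2R)-2-methyl-10-phenyldecyl]cyclobutan-1-one | C[C@H](CCCCCCCCc1ccccc1)CC1(C)CCC1=O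
F9 | step 4 | N-[(2S)-2-(methoxymethyl)pyrrolidin-1-yl]-2-methyl-2-[(2R)-2-methyl-10-phenyldecyl]cyclobutan-1-imine | C[C@H](CCCCCCCCc1ccccc1)CC1(C)CCC1=NN1CCC[C@H]1COC
F10 | step 4 | (4R)-N-[(2S)-2-(methoxymethyl)pyrrolidin-1-yl]-2,4-dimethyl-2-[(2R)-2-methyl-10-phenyldecyl]cyclobutan-1-imine | C[C@H](CCCCCCCCc1ccccc1)CC1(C)C[C@@H](C)C1=NN1CCC[C@H]1COC
F11 | step 7 | methyl 2-{(2R)-1-hydroxy-2,4-dimethyl-4-[(2R)-2-methyl-10-phenyldecyl]cyclobutyl}acetate | C[C@H](CCCCCCCCc1ccccc1)CC1(C)C[C@@H](C)C1(O)CC(=O)OC
F12 | step 7 | methyl 2-{(3S,4R,6S)-3-hydroxy-4,6-dimethyl-6-[(2R)-2-methyl-10-phenyldecyl]-1,2-dioxan-3-yl}acetate | C[C@H](CCCCCCCCc1ccccc1)C[C@@]1(C)C[C@@H](C)[C@](O)(CC(=O)OC)OO1
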